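**Retrosynthetic overview**

- Chondrillin ← acid-catalysed ketal exchange at C6 in methanol (separation of the C6 epimers, the unwanted one recycled) ← the 6-methoxy-3,6-dihydro-1,2-dioxine as both C6 epimers.
- Dioxine ring (the only ring, formed last) ← one-pot formal [4+2] annulation: the O1–C6 bond by acid-catalysed addition of methyl (3R,4E)-3-hydroperoxyhex-4-enoate to 1-hexadecyl-1-methoxyallene, then ring closure at C4=C5 by ring-closing metathesis (RCM) with loss of propene.
- Hydroperoxide ← amine-catalysed enantioselective conjugate addition of 2-hydroperoxy-2-methoxypropane to sorbaldehyde (sets C3), Pinnick oxidation, esterification, peroxyketal hydrolysis; allene ← C1-lithiation of methoxyallene and alkylation with 1-iodohexadecane.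
- Enabling feature: the ring double bond C4=C5 lies between two oxygen-bearing sp3 carbons (C3 and the ketal carbon C6) bridged by O1–O2. The ring is therefore a cyclic bis-allylic peroxide: each CH= carbon can be carried as an alkene terminus, and the ketal carbon C6 (OMe, O–O, vinyl) is the adduct of a hydroperoxide with an alkoxyallene.

Key step: step 7

Assumption: the facial sense of the amine-catalysed peroxidation follows the steric-shielding model of diarylprolinol silyl ether iminium ions (the (R)-catalyst leading to 3R); if the sense proved opposite, the (S)-catalyst would be used.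

**Route**

Step 1
Reactants: 1 2,3-dimethylbut-2-ene
Product: 3 2-hydroperoxy-2-methoxypropane, via acetone O-oxide 2 (not isolated)
Conditions: O3, MeOH/CH2Cl2, −78 °C; kept as a titrated solution
Reagents that add atoms: ozone [O-][O+]=O; methanol CO
Why: Ozonolysis in methanol (Criegee mechanism): cycloreversion of the primary ozonide of the symmetrical alkene gives acetone and the carbonyl oxide 2, which methanol traps as the α-methoxy hydroperoxide; no stereocentre is formed.

Step 2
Reactants: 4 (2E,4E)-hexa-2,4-dienal (sorbaldehyde); 3 2-hydroperoxy-2-methoxypropane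
Product: 5 (3R,4E)-3-[(2-methoxypropan-2-yl)peroxy]hex-4-enal
Conditions: (R)-2-[bis(3,5-bis(trifluoromethyl)phenyl)(trimethylsilyloxy)methyl]pyrrolidine (10 mol%), PhCO2H (10 mol%), toluene, 0 °C
Reagents that add atoms: none
Why: Iminium-catalysed enantioselective oxa-Michael addition of a hydroperoxide to an enal: the E,s-trans iminium ion of 4 is shielded on one face by the diaryl(silyloxy)methyl group, the peroxide oxygen adds 1,4 (the faster site compared with the methyl-bearing 1,6 terminus) to the open face and sets C3 as R, and low temperature plus the acid co-catalyst should favour protonation of the enamine over its closure to an epoxide.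

Step 3
Reactants: 5 (3R,4E)-3-[(2-methoxypropan-2-yl)peroxy]hex-4-enal
Product: 6 (3R,4E)-3-[(2-methoxypropan-2-yl)peroxy]hex-4-enoic acid
Conditions: NaClO2, NaH2PO4, 2-methyl-2-butene, t-BuOH/H2O, 0 °C
Reagents that add atoms: sodium chlorite [Na+].[O-]Cl=O
Why: Pinnick oxidation: chlorous acid adds to the aldehyde and fragments to the acid under buffered, non-basic conditions that avoid E1cB loss of the β-peroxide, while 2-methyl-2-butene removes HOCl before it reaches the disubstituted alkene; C3 is untouched.

Step 4
Reactants: 6 (3R,4E)-3-[(2-methoxypropan-2-yl)peroxy]hex-4-enoic acid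
Product: 7 methyl (3R,4E)-3-[(2-methoxypropan-2-yl)peroxy]hex-4-enoate
Conditions: TMSCHN2, MeOH/toluene, 0 °C
Reagents that add atoms: (trimethylsilyl)diazomethane C[Si](C)(C)C=[N+]=[N-]
Why: Esterification with (trimethylsilyl)diazomethane: the acid protonates the reagent, methanol desilylates it to diazomethane in the flask and the carboxylate is O-methylated with loss of N2 under neutral conditions that leave the peroxyketal and C3 intact.

Step 5
Reactants: 7 methyl (3R,4E)-3-[(2-methoxypropan-2-yl)peroxy]hex-4-enoate
Product: 8 methyl (3R,4E)-3-hydroperoxyhex-4-enoate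
Conditions: AcOH/THF/H2O (4:2:1), rt
Reagents that add atoms: none
Why: Acid-catalysed hydrolysis of the 2-methoxypropan-2-yl peroxyketal (the standard unmasking of a protected hydroperoxide) releases acetone and methanol from the ketal carbon without breaking the C3–O bond, so the R configuration is retained.

Step 6
Reactants: 9 methoxyallene (1-methoxypropa-1,2-diene); 10 1-iodohexadecane
Product: 12 3-methoxynonadeca-1,2-diene (1-hexadecyl-1-methoxyallene), via 1-lithio-1-methoxyallene 11 (not isolated)
Conditions: n-BuLi, THF, −40 °C; then 10, −40 °C to rt
Reagents that add atoms: none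
Why: Deprotonation of methoxyallene at the oxygen-bearing sp2 carbon and SN2 alkylation of the lithioallene with the primary iodide gives the 1-alkyl-1-methoxyallene; no stereocentre is formed.

Step 7
Reactants: 8 methyl (3R,4E)-3-hydroperoxyhex-4-enoate; 12 3-methoxynonadeca-1,2-diene
Product: 14 methyl 2-[(3R,6RS)-6-hexadecyl-6-methoxy-3,6-dihydro-1,2-dioxin-3-yl]acetate (both C6 epimers), via mixed peroxyketal 13 (not isolated)
Conditions: PPTS (5 mol%), CH2Cl2, 0 °C (12 in slight excess); then NaHCO3, second-generation Hoveyda–Grubbs catalyst (5 mol%), CH2Cl2 (0.01 M), 40 °C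
Reagents that add atoms: none
Why: Proposed new method: a one-pot formal [4+2] annulation of an allylic hydroperoxide with a 1-alkyl-1-alkoxyallene: PPTS protonates the central allene carbon of 12, the hydroperoxide oxygen of 8 captures the resulting 1-methoxyallyl cation at its oxygen-bearing carbon to give the bis-allylic peroxyketal 13 (O1–C6 bond), and the ruthenium alkylidene then joins the propenyl CH on C3 to the vinyl CH on C6 with loss of propene (C4=C5 bond), so that two acyclic fragments become the complete 6-methoxy-3,6-dihydro-1,2-dioxine in one flask. The closest known reaction types are the PPTS-catalysed addition of hydroperoxides to 2-methoxypropene, the O–H addition of alcohols to alkoxyallenes followed by RCM to 2-alkoxy-3,6-dihydro-2H-pyrans, and the RCM of bis-allylic dialkyl peroxides to 3,6-dihydro-1,2-dioxines. The ring is closed by RCM (six-membered ene–ene closure through a ruthenacyclobutane), and the ring size enforces the cis C4=C5 geometry. C3 enters from 8 with no bond to it broken and stays R, whereas C6 is created by attack on a planar cation lying 1,4 across the O–O bond from C3 and is therefore not controlled here; both epimers should cyclise and are resolved in step 8. The step needs O-attack at the ketal carbon and not at the CH2 terminus of the cation (secured by the methoxy group, which localises the charge there), absence of free OOH when the ruthenium is added (secured by the slight excess of 12 and by quenching the acid with NaHCO3, because hydroperoxides but not dialkyl peroxides destroy the alkylidene), and ring closure in preference to cross-metathesis (secured by high dilution and the favourable six-membered ring).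

Step 8
Reactants: 14 methyl 2-[(3R,6RS)-6-hexadecyl-6-methoxy-3,6-dihydro-1,2-dioxin-3-yl]acetate (both C6 epimers)
Product: 15 chondrillin (methyl 2-[(3R,6S)-6-hexadecyl-6-methoxy-3,6-dihydro-1,2-dioxin-3-yl]acetate)
Conditions: TsOH·H2O (5 mol%), MeOH, 0 °C to rt; chromatography; 6R epimer resubmitted
Reagents that add atoms: methanol CO
Why: Acid-catalysed ketal exchange: both C6 epimers ionise to the same ring-retained, allyl-stabilised peroxycarbenium ion and re-add methanol, so C6 is set under equilibrium control without an expected strong bias; the 6S epimer (hexadecyl chain cis to the C3 side chain, OMe trans to it) is separated by chromatography and the 6R epimer is returned to the equilibration, while C3 is not touched.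

**Compound list**

1 | 2,3-dimethylbut-2-ene | CC(C)=C(C)C | starting material
2 | acetone O-oxide (carbonyl oxide) | CC(C)=[O+][O-] | intermediate
3 | 2-hydroperoxy-2-methoxypropane | COC(C)(C)OO | intermediate
4 | (2E,4E)-hexa-2,4-dienal (sorbaldehyde) | C/C=C/C=C/C=O | starting material
5 | (3R,4E)-3-[(2-methoxypropan-2-yl)peroxy]hex-4-enal | C/C=C/[C@@H](CC=O)OOC(C)(C)OC | intermediate
6 | (3R,4E)-3-[(2-methoxypropan-2-yl)peroxy]hex-4-enoic acid | C/C=C/[C@@H](CC(=O)O)OOC(C)(C)OC | intermediate
7 | methyl (3R,4E)-3-[(2-methoxypropan-2-yl)peroxy]hex-4-enoate | C/C=C/[C@@H](CC(=O)OC)OOC(C)(C)OC | intermediate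
8 | methyl (3R,4E)-3-hydroperoxyhex-4-enoate | C/C=C/[C@@H](CC(=O)OC)OO | intermediate
9 | methoxyallene (1-methoxypropa-1,2-diene) | C=C=COC | starting material
10 | 1-iodohexadecane | CCCCCCCCCCCCCCCCI | starting material
11 | 1-lithio-1-methoxyallene | C=C=C([Li])OC | intermediate
12 | 3-methoxynonadeca-1,2-diene (1-hexadecyl-1-methoxyallene) | C=C=C(OC)CCCCCCCCCCCCCCCC | intermediate
13 | methyl (3R,4E)-3-{[(3RS)-3-methoxynonadec-1-en-3-yl]peroxy}hex-4-enoate (both epimers at the ketal carbon) | C/C=C/[C@@H](CC(=O)OC)OOC(OC)(C=C)CCCCCCCCCCCCCCCC | intermediate
14 | methyl 2-[(3R,6RS)-6-hexadecyl-6-methoxy-3,6-dihydro-1,2-dioxin-3-yl]acetate (both C6 epimers) | CCCCCCCCCCCCCCCCC1(OC)C=C[C@@H](CC(=O)OC)OO1 | intermediate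
15 | chondrillin, methyl 2-[(3R,6S)-6-hexadecyl-6-methoxy-3,6-dihydro-1,2-dioxin-3-yl]acetate | CCCCCCCCCCCCCCCC[C@@]1(OC)C=C[C@@H](CC(=O)OC)OO1 | target

**Step count and risks**

Total steps: 8. Longest linear sequence: 7 (steps 1, 2, 3, 4, 5, 7, 8).

Steps most likely to fail:

(1) Step 7 (proposed new method). What may go wrong: capture of the methoxyallyl cation at its CH2 terminus, acid-induced release of the hydroperoxide from the acyclic peroxyketal during the warm metathesis stage, and deactivation of the ruthenium alkylidene by residual OOH or excess allene. Fallback with known chemistry, setting out from 12 and 8 and returning at 14: 12 is treated with methanol and catalytic PPTS (acid-catalysed alcohol addition to an alkoxyallene) to give 3,3-dimethoxynonadec-1-ene F1. Ketal exchange of F1 with 8 (PPTS, CH2Cl2, 4 Å molecular sieves, the usual way to peroxyketals from dimethyl ketals) then gives 13, which is now isolated and purified on neutralised silica. RCM of pure 13 in a separate flask with the second-generation Hoveyda–Grubbs catalyst (CH2Cl2, 40 °C, high dilution) should give 14.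

(2) Step 2. What may go wrong: erosion of enantiopurity through insufficient facial discrimination on the iminium ion, together with loss of material by closure of the enamine to an epoxide. Fallback that replaces catalyst control by classical resolution, setting out from 8 of insufficient enantiopurity and returning at 8: the chiral enol ether 2-{[(1R,2S)-2-phenylcyclohexyl]oxy}prop-1-ene F2 is made from commercial (1R,2S)-2-phenylcyclohexanol and 2-methoxypropene. PPTS-catalysed addition of 8 to F2 gives the diastereomeric peroxyketals methyl (3R,4E)-3-[(2-{[(1R,2S)-2-phenylcyclohexyl]oxy}propan-2-yl)peroxy]hex-4-enoate F3 and its (3S) diastereomer F4. F3 is separated by chromatography and hydrolysed (AcOH/THF/H2O) to enantiopure 8.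

(3) Step 8. What may go wrong: no useful thermodynamic bias between the C6 epimers, so that throughput rests on repeated recycling. Fallback that changes from substitution at C6 to alkylation at oxygen, setting out from 14 and returning at 15: mild hydrolysis of 14 (TsOH cat., THF/H2O) gives the cyclic peroxy hemiketal methyl 2-[(3R,6RS)-6-hexadecyl-6-hydroxy-3,6-dihydro-1,2-dioxin-3-yl]acetate F5. Purdie-type O-methylation of F5 (MeI, Ag2O, CH2Cl2) leaves the C6–O bond intact, so the epimer ratio is set kinetically by the relative reactivity of the interconverting hemiketal anomers and not by the ketal equilibrium. Chromatography then gives 15.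

**Further compounds**

F1 | step 7 | 3,3-dimethoxynonadec-1-ene | C=CC(OC)(OC)CCCCCCCCCCCCCCCC
F2 | step 2 | 2-{[(1R,2S)-2-phenylcyclohexyl]oxy}prop-1-ene | C=C(C)O[C@@H]1CCCC[C@H]1c1ccccc1
F3 | step 2 | methyl (3R,4E)-3-[(2-{[(1R,2S)-2-phenylcyclohexyl]oxy}propan-2-yl)peroxy]hex-4-enoate | C/C=C/[C@@H](CC(=O)OC)OOC(C)(C)O[C@@H]1CCCC[C@H]1c1ccccc1
F4 | step 2 | methyl (3S,4E)-3-[(2-{[(1R,2S)-2-phenylcyclohexyl]oxy}propan-2-yl)peroxy]hex-4-enoate | C/C=C/[C@H](CC(=O)OC)OOC(C)(C)O[C@@H]1CCCC[C@H]1c1ccccc1
F5 | step 8 | methyl 2-[(3R,6RS)-6-hexadecyl-6-hydroxy-3,6-dihydro-1,2-dioxin-3-yl]acetate | CCCCCCCCCCCCCCCCC1(O)C=C[C@@H](CC(=O)OC)OO1
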